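The data come from a simulation with constants of no real substance; the scatter is artificial.

Take slowness out of the picture first: the readings of the spring run stop creeping by 0.833 h. The flask charges a racemate of left-handed substrate and right-handed substrate with a partner, a single-handed free catalyst and a racemization catalyst. The spring run is this same flask, followed so far.

all flasks: left-handed substrate 20 mM; right-handed substrate 20 mM; free catalyst 1.8 mM

|  | partner | racemization catalyst | remark | time |
|---|---|---|---|---|
| spring | 50 mM | 1 mM | the very flask that is asked about, followed so far |  |
| autumn | 34 mM | 1 mM | run made earlier |  |
| flask | 50.0 mM | 1.0 mM |  | 5.0 h |

- spring (time / h: left-handed product / %, right-handed substrate / %, right-handed product / %): 0.167: 16.7, 39.1, 8.7; 0.500: 18.5, 35.4, 9.7; 0.833: 19.9, 35.2, 11.0; 1.33: 19.6, 35.0, 9.8; 2.00: 18.7, 34.5, 10.1; 2.50: 18.3, 35.5, 9.9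
- autumn (time / h: left-handed product / %, right-handed substrate / %, right-handed product / %): 0.833: 13.7, 39.9, 7.7; 1.50: 14.6, 39.3, 7.0; 2.50: 13.7, 39.6, 6.8; 3.00: 14.3, 40.1, 7.4; 4.00: 13.2, 39.5, 6.7; 5.00: 14.0, 39.8, 6.6

(standard deviation of a reading: 0.5 percentage points)

- the state of affairs at 5.0 h: stopped, and by what, or still going (it is still moving / the partner has run out first / no working catalyst is left / all of the left-handed substrate has reacted / forward and back rates have come level)
- the left-handed product standing at 5.0 h, as a percentage of the left-handed substrate and right-handed substrate together charged
- the right-handed substrate standing at 5.0 h, as a percentage of the left-handed substrate and right-handed substrate together charged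
- the right-handed product standing at 5.0 h, as a percentage of the left-handed substrate and right-handed substrate together charged

- free catalyst is single-handed; left-handed substrate and right-handed substrate are mirror images of each other, charged as a racemate, each of them at the stated concentration
- the earlier runs were read with a standard deviation of 0.5 percentage points
- the reaction counts as stopped when no species that holds the left-handed substrate and right-handed substrate together changes by six tenths of a point or more over the second half of the time

Read the spring table down its columns. Right-handed substrate reads 35.2% at 0.833 h and 35.5% at 2.50 h, and the products wander about a level from that row on. Now set the autumn table beside it: the catalyst charges are equal, the partner is 34 mM instead of 50 mM, and both products read lower in autumn at the last row.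

So compare the levels by one number, the product share of the partner: the mean of both products together read on the level, in mM, over the partner charged. The spring rows from 0.833 h give 23.5%, and the autumn rows give 24.6%. So in these two runs, which differ in the partner charge, the level goes with that charge.

Carry the spring share forward: it puts both products together at 29.3% of the substrate charged, and I expect that to stand at 5.0 h. The other 76.5% of the partner is not in product, and no column shows where it is. A side path for the partner and a dying catalyst both fit this share, so do not name the stopper from it.

The forecast names one: no working catalyst is left, on the ground “That fits a catalyst dying at a fixed rate”. It gives 19% left-handed product, 35.1% right-handed substrate and 10.1% right-handed product.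

The simulation gives the partner has run out first, with 19.3% left-handed product, 35.4% right-handed substrate and 9.98% right-handed product: the three amounts lie inside the forecast's ranges, but the stopper is another one.

    partner + free catalyst + left-handed substrate → free catalyst + left-handed product (k = 1200 M⁻² min⁻¹)
    partner + free catalyst + right-handed substrate → free catalyst + right-handed product (k = 590 M⁻² min⁻¹)
    left-handed substrate + racemization catalyst ⇌ right-handed substrate + racemization catalyst, rate k3*[racemization catalyst]*[left-handed substrate] forward; the back reaction follows from the equilibrium constant (k = 120 M⁻¹ min⁻¹)
    partner → decomposed reagent (k = 0.0940 min⁻¹)
    2 free catalyst → spent catalyst (k = 44.0 M⁻¹ min⁻¹)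

At the start the partner goes to decomposed reagent 2.2 times as fast as it goes to left-handed product, and at 5.00 h the flask keeps 0% of its partner against 71% of its right-handed substrate: the partner is the limiting reagent. The share read in spring leaves 38.3 mM of partner outside the products of this flask, which holds 38.3 mM of decomposed reagent at that time. In the neighbouring flask with 12 mM of partner, the share gives 7.04% for both products together, and that flask stands at 7.85%.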